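**Plan**

- Numbering: the target chain runs from C1 (CH2OAc) to C12 (lactone C=O); C6 is the carbinol carbon and C7 the quaternary ring carbon.
- Retrosynthesis: the oxepinone is opened at the C7–O–C12 ester bond, C10=C11 is cut by a Z-selective and C2=C3 by an E-selective Horner–Wadsworth–Emmons reaction, and C4–C5 and C8–C9 are then cut together.
- Enabling feature: C5–C6–C7(CH3)–C8 carries oxygen only on C6 and C7 and ends in two CH2 groups, so it is the 1,2:3,4-dianhydro form of 2-C-methyl-D-erythritol, a bis-epoxide electrophilic at C5 and C8; the seven-membered ring (O, C7 to C12) is closed only later.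
- Forward: prenol gives the bis-epoxide; one flask joins methallyl at C5 and cyanomethyl at C8; the chain grows first at C3 (ozonolysis, olefination, reduction, acetate), then at C10 (Z-olefination); lactonisation forms the only ring and desilylation ends the route.
- Stereochemistry: one Sharpless epoxidation (L-(+)-diethyl tartrate) sets both centres; C6 is inverted once during epoxide migration, after which no C–O bond at C6 or C7 is broken; the 2E and 10Z alkenes come from the two olefinations.

Key step: step 7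

**Route**

Step 1
Reactants: 1 prenol (3-methylbut-2-en-1-ol)
Product: 2 benzyl prenyl ether
Conditions: NaH, BnBr, n-Bu4NI (cat.), THF, 0 °C → rt
Reagents that add atoms: benzyl bromide BrCc1ccccc1
Why: Williamson etherification of a primary allylic alkoxide with a benzylic bromide is clean, and the benzyl group can later be removed by neutral hydrogenolysis.

Step 2
Reactants: 2 benzyl prenyl ether
Product: 3 (2E)-4-(benzyloxy)-2-methylbut-2-en-1-ol
Conditions: SeO2 (cat.), t-BuOOH, salicylic acid (cat.), CH2Cl2, rt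
Reagents that add atoms: tert-butyl hydroperoxide CC(C)(C)OO (oxygen source, relayed by catalytic selenium dioxide O=[Se]=O)
Why: Riley allylic oxidation (ene reaction, then 2,3-sigmatropic shift) hydroxylates the methyl group trans to the CH2OBn substituent of the trisubstituted alkene, which gives the E allylic alcohol.

Step 3
Reactants: 3 (2E)-4-(benzyloxy)-2-methylbut-2-en-1-ol
Product: 4 [(2S,3S)-3-[(benzyloxy)methyl]-2-methyloxiran-2-yl]methanol
Conditions: Ti(OiPr)4 (cat.), L-(+)-diethyl tartrate (cat.), t-BuOOH, 4 Å molecular sieves, CH2Cl2, −20 °C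
Reagents that add atoms: tert-butyl hydroperoxide CC(C)(C)OO
Why: Sharpless asymmetric epoxidation of the titanium-bound allylic alkoxide, in which the L-(+)-tartrate ligand directs peroxide oxygen to the alkene face that gives the (2S,3S)-epoxide as is the rule for E-configured 2,3-disubstituted allylic alcohols, fixes C7 as S and sets C6 provisionally.

Step 4
Reactants: 4 [(2S,3S)-3-[(benzyloxy)methyl]-2-methyloxiran-2-yl]methanol
Product: 5 [(2S,3S)-3-[(benzyloxy)methyl]-2-methyloxiran-2-yl]methyl methanesulfonate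
Conditions: MsCl, Et3N, CH2Cl2, 0 °C
Reagents that add atoms: methanesulfonyl chloride CS(=O)(=O)Cl
Why: Mesylation of the primary alcohol under amine base leaves the epoxide untouched and places the leaving group on C8.

Step 5
Reactants: 5 [(2S,3S)-3-[(benzyloxy)methyl]-2-methyloxiran-2-yl]methyl methanesulfonate
Product: 6 [(2S,3S)-3-(hydroxymethyl)-2-methyloxiran-2-yl]methyl methanesulfonate
Conditions: H2 (1 atm), Pd/C, EtOAc, rt
Reagents that add atoms: none
Why: Catalytic hydrogenolysis of the benzyl ether over palladium on carbon is neutral, so the non-benzylic epoxide and the mesylate should survive while the C5 hydroxyl is freed.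

Step 6
Reactants: 6 [(2S,3S)-3-(hydroxymethyl)-2-methyloxiran-2-yl]methyl methanesulfonate
Product: 8 (2S)-2-methyl-2-[(2R)-oxiran-2-yl]oxirane, via sodium alkoxide 7 (not isolated)
Conditions: NaH, THF, 0 °C → rt; filtration, distillation under reduced pressure
Reagents that add atoms: none
Why: Payne rearrangement followed by intramolecular Williamson-type closure, in which the C5 alkoxide opens the epoxide at C6 by SN2 with inversion (C6 becomes R) and the tertiary C7 alkoxide thus released displaces the neighbouring mesylate irreversibly without breaking the C7–O bond, should give the (6R,7S) bis-epoxide.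

Step 7
Reactants: 8 (2S)-2-methyl-2-[(2R)-oxiran-2-yl]oxirane; 9 methallylmagnesium chloride; 10 acetonitrile
Product: 12 (4S,5R)-4,5-dihydroxy-4,8-dimethylnon-8-enenitrile, via chloromagnesium alkoxide 11 (not isolated)
Conditions: 9 (1.05 equiv), CuI (10 mol %), THF, −40 °C; then LiCH2CN (3 equiv, from 10 and n-BuLi, THF, −78 °C), −78 °C → rt; aq. NH4Cl
Reagents that add atoms: methallylmagnesium chloride CC(=C)C[Mg]Cl; acetonitrile CC#N (used as lithioacetonitrile [Li]CC#N)
Why: Two SN2 openings of terminal epoxides run in one flask: the allylcopper species formed from 9 and CuI attacks C5 of the monosubstituted oxirane to make C4–C5 and alkoxide 11, and lithioacetonitrile then attacks C8 of the 2,2-disubstituted oxirane to make C8–C9. The closest known reactions are the copper-catalysed Grignard opening and the lithiated-nitrile opening of terminal epoxides, as applied to bis-epoxide linchpins. No ring is closed and no stereocentre is created, because both nucleophiles attack CH2 carbons, so the C6–O and C7–O bonds stay intact and the (6R,7S) configuration of 8 passes unchanged into 12. The selectivity needed is attack at C5 before C8 by the first nucleophile, and the substrate secures it because C5 adjoins a CH carbon whereas C8 is neopentyl-like beside quaternary C7, a difference that one equivalent of Grignard reagent at low temperature can exploit. If alkoxide 11 should equilibrate by Payne rearrangement, the internal epoxide isomer is far less reactive towards the nitrile anion and reverts to 11 by a second inversion at C7, so both pathways converge on 12. The nitrile supplies C10 at the aldehyde oxidation level for the later olefination.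

Step 8
Reactants: 12 (4S,5R)-4,5-dihydroxy-4,8-dimethylnon-8-enenitrile
Product: 14 (4S,5R)-5-[(tert-butyldimethylsilyl)oxy]-4,8-dimethyl-4-[(trimethylsilyl)oxy]non-8-enenitrile, via tert-butyldimethylsilyl monoether 13 (not isolated)
Conditions: TBSOTf (1.05 equiv), 2,6-lutidine, CH2Cl2, −78 °C; then TMSOTf, −78 → 0 °C
Reagents that add atoms: tert-butyldimethylsilyl trifluoromethanesulfonate CC(C)(C)[Si](C)(C)OS(=O)(=O)C(F)(F)F; trimethylsilyl trifluoromethanesulfonate C[Si](C)(C)OS(=O)(=O)C(F)(F)F
Why: Silyl ether formation with silyl triflates follows steric accessibility, so the bulky reagent takes the secondary C6 hydroxyl at −78 °C and the small one then caps the tertiary C7 hydroxyl, giving two ethers of graded lability that later prevent lactol formation and oxa-Michael addition.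

Step 9
Reactants: 14 (4S,5R)-5-[(tert-butyldimethylsilyl)oxy]-4,8-dimethyl-4-[(trimethylsilyl)oxy]non-8-enenitrile
Product: 15 (4S,5R)-5-[(tert-butyldimethylsilyl)oxy]-4-methyl-8-oxo-4-[(trimethylsilyl)oxy]nonanenitrile
Conditions: O3, CH2Cl2, −78 °C; then PPh3, −78 °C → rt
Reagents that add atoms: ozone [O-][O+]=O
Why: Ozonolysis with reductive work-up cleaves the only alkene present, the 1,1-disubstituted one, to the C3 methyl ketone, while nitrile and silyl ethers are inert.

Step 10
Reactants: 15 (4S,5R)-5-[(tert-butyldimethylsilyl)oxy]-4-methyl-8-oxo-4-[(trimethylsilyl)oxy]nonanenitrile; 16 triethyl phosphonoacetate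
Product: 17 ethyl (2E,6R,7S)-6-[(tert-butyldimethylsilyl)oxy]-9-cyano-3,7-dimethyl-7-[(trimethylsilyl)oxy]non-2-enoate
Conditions: 16, NaH, THF, 0 °C → 50 °C
Reagents that add atoms: triethyl phosphonoacetate CCOC(=O)CP(=O)(OCC)OCC
Why: Horner–Wadsworth–Emmons olefination of a methyl ketone under equilibrating conditions places the ester trans to the larger CH2 substituent, so the 2E enoate should predominate and the minor 2Z isomer is to be removed by chromatography.

Step 11
Reactants: 17 ethyl (2E,6R,7S)-6-[(tert-butyldimethylsilyl)oxy]-9-cyano-3,7-dimethyl-7-[(trimethylsilyl)oxy]non-2-enoate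
Product: 18 (4S,5R,8E)-5-[(tert-butyldimethylsilyl)oxy]-10-hydroxy-4,8-dimethyl-4-[(trimethylsilyl)oxy]dec-8-enal
Conditions: i-Bu2AlH (4 equiv), CH2Cl2, −78 → −20 °C; aq. potassium sodium tartrate (KNaC4H4O6)
Reagents that add atoms: water O
Why: Hydride reduction with i-Bu2AlH converts the conjugated ester by 1,2-addition into the allylic alcohol and stops at the N-aluminio imine for the nitrile, which hydrolyses to the aldehyde on aqueous work-up, while both silyl ethers are inert.

Step 12
Reactants: 18 (4S,5R,8E)-5-[(tert-butyldimethylsilyl)oxy]-10-hydroxy-4,8-dimethyl-4-[(trimethylsilyl)oxy]dec-8-enal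
Product: 19 (2E,6R,7S)-6-[(tert-butyldimethylsilyl)oxy]-3,7-dimethyl-10-oxo-7-[(trimethylsilyl)oxy]dec-2-en-1-yl acetate
Conditions: Ac2O, pyridine, DMAP (cat.), CH2Cl2, 0 °C
Reagents that add atoms: acetic anhydride CC(=O)OC(C)=O
Why: DMAP-catalysed acylation esterifies the only free hydroxyl, the primary allylic one, and leaves the aldehyde untouched at 0 °C.

Step 13
Reactants: 20 diphenyl phosphite; 21 allyl bromoacetate
Product: 22 prop-2-en-1-yl 2-(diphenoxyphosphoryl)acetate
Conditions: Et3N, CH2Cl2, 0 °C → rt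
Reagents that add atoms: allyl bromoacetate C=CCOC(=O)CBr
Why: Michaelis–Becker-type P-alkylation of the phosphite by an α-bromo ester under amine base gives the diaryl phosphonoacetate required for Z-selective olefination.

Step 14
Reactants: 22 prop-2-en-1-yl 2-(diphenoxyphosphoryl)acetate; 23 5-bromo-2-methylpent-2-ene
Product: 24 prop-2-en-1-yl 2-(diphenoxyphosphoryl)-6-methylhept-5-enoate (racemic)
Conditions: NaH, DMSO, rt; then 23, NaI (cat.), rt → 50 °C
Reagents that add atoms: 5-bromo-2-methylpent-2-ene CC(C)=CCCBr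
Why: C-Alkylation of the stabilised phosphonoacetate anion by a primary bromide under iodide catalysis installs the homoprenyl chain, and monoalkylation is favoured because the product anion is more hindered.

Step 15
Reactants: 19 (2E,6R,7S)-6-[(tert-butyldimethylsilyl)oxy]-3,7-dimethyl-10-oxo-7-[(trimethylsilyl)oxy]dec-2-en-1-yl acetate; 24 prop-2-en-1-yl 2-(diphenoxyphosphoryl)-6-methylhept-5-enoate
Product: 25 prop-2-en-1-yl (2Z,6S,7R,10E)-12-(acetyloxy)-7-[(tert-butyldimethylsilyl)oxy]-6,10-dimethyl-2-(4-methylpent-3-en-1-yl)-6-[(trimethylsilyl)oxy]dodeca-2,10-dienoate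
Conditions: 24 (1.2 equiv), NaH (1.1 equiv), THF, 0 °C; then 19, −78 → 0 °C
Reagents that add atoms: prop-2-en-1-yl 2-(diphenoxyphosphoryl)-6-methylhept-5-enoate C=CCOC(=O)C(CCC=C(C)C)P(=O)(Oc1ccccc1)Oc1ccccc1
Why: In this Z-selective Horner–Wadsworth–Emmons variant the electron-poor phenoxy groups on phosphorus make collapse of the kinetically formed syn-oxaphosphetane faster than its reversal, so the ester should end cis to the C9 chain (the 10Z alkene of the target), and the stabilised phosphonate anion is too weakly basic to harm the acetate.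

Step 16
Reactants: 25 prop-2-en-1-yl (2Z,6S,7R,10E)-12-(acetyloxy)-7-[(tert-butyldimethylsilyl)oxy]-6,10-dimethyl-2-(4-methylpent-3-en-1-yl)-6-[(trimethylsilyl)oxy]dodeca-2,10-dienoate
Product: 27 (2Z,6S,7R,10E)-12-(acetyloxy)-7-[(tert-butyldimethylsilyl)oxy]-6-hydroxy-6,10-dimethyl-2-(4-methylpent-3-en-1-yl)dodeca-2,10-dienoic acid, via trimethylsilyl ether acid 26 (not isolated)
Conditions: Pd(PPh3)4 (3 mol %), morpholine, THF, 0 °C; then AcOH–H2O, rt
Reagents that add atoms: none
Why: In this Tsuji–Trost deallylation zerovalent palladium ionises the unsubstituted allyl ester much faster than the 3,3-disubstituted allylic acetate and morpholine traps the allyl fragment, after which mild aqueous acid hydrolyses only the labile tertiary trimethylsilyl ether and leaves the hindered TBS ether in place.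

Step 17
Reactants: 27 (2Z,6S,7R,10E)-12-(acetyloxy)-7-[(tert-butyldimethylsilyl)oxy]-6-hydroxy-6,10-dimethyl-2-(4-methylpent-3-en-1-yl)dodeca-2,10-dienoic acid
Product: 29 (2E,6R)-6-[(tert-butyldimethylsilyl)oxy]-3-methyl-6-[(2S)-2-methyl-6-(4-methylpent-3-en-1-yl)-7-oxo-2,3,4,7-tetrahydrooxepin-2-yl]hex-2-en-1-yl acetate, via mixed anhydride 28 (not isolated)
Conditions: 2,4,6-trichlorobenzoyl chloride, Et3N, THF, rt; then slow addition to DMAP, toluene, 80 °C (high dilution)
Reagents that add atoms: none
Why: In this Yamaguchi lactonisation the acylpyridinium ion formed from the mixed anhydride is attacked by the only free hydroxyl, the tertiary one on C7, in a 7-exo-trig acyl substitution that the Z alkene preorganises, and because the C6 oxygen is silylated no eight-membered lactone can form.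

Step 18
Reactants: 29 (2E,6R)-6-[(tert-butyldimethylsilyl)oxy]-3-methyl-6-[(2S)-2-methyl-6-(4-methylpent-3-en-1-yl)-7-oxo-2,3,4,7-tetrahydrooxepin-2-yl]hex-2-en-1-yl acetate
Product: 30 (2E,6R)-6-hydroxy-3-methyl-6-[(2S)-2-methyl-6-(4-methylpent-3-en-1-yl)-7-oxo-2,3,4,7-tetrahydrooxepin-2-yl]hex-2-en-1-yl acetate (target)
Conditions: HF·pyridine, pyridine, THF, 0 °C → rt
Reagents that add atoms: none
Why: Fluoride-mediated desilylation under buffered, weakly acidic conditions should free the C6 hydroxyl without acyl migration, loss of the acetate or conjugate addition to the unsaturated lactone.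

**Compound list**

1 | prenol (3-methylbut-2-en-1-ol) | CC(C)=CCO | starting material
2 | benzyl prenyl ether, {[(3-methylbut-2-en-1-yl)oxy]methyl}benzene | CC(C)=CCOCc1ccccc1 | intermediate
3 | (2E)-4-(benzyloxy)-2-methylbut-2-en-1-ol | OC/C(C)=C/COCc1ccccc1 | intermediate
4 | [(2S,3S)-3-[(benzyloxy)methyl]-2-methyloxiran-2-yl]methanol | OC[C@]1(C)O[C@H]1COCc1ccccc1 | intermediate
5 | [(2S,3S)-3-[(benzyloxy)methyl]-2-methyloxiran-2-yl]methyl methanesulfonate | CS(=O)(=O)OC[C@]1(C)O[C@H]1COCc1ccccc1 | intermediate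
6 | [(2S,3S)-3-(hydroxymethyl)-2-methyloxiran-2-yl]methyl methanesulfonate | CS(=O)(=O)OC[C@]1(C)O[C@H]1CO | intermediate
7 | sodium (2S)-1-[(methanesulfonyl)oxy]-2-[(2R)-oxiran-2-yl]propan-2-olate | CS(=O)(=O)OC[C@](C)([O-])[C@H]1CO1.[Na+] | intermediate (not isolated)
8 | (2S)-2-methyl-2-[(2R)-oxiran-2-yl]oxirane | C1O[C@H]1[C@]2(C)CO2 | intermediate
9 | methallylmagnesium chloride | CC(=C)C[Mg]Cl | starting material
10 | acetonitrile | CC#N | starting material
11 | chloromagnesium (1R)-4-methyl-1-[(2S)-2-methyloxiran-2-yl]pent-4-en-1-olate | C=C(C)CC[C@@H](O[Mg]Cl)[C@]1(C)CO1 | intermediate (not isolated)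
12 | (4S,5R)-4,5-dihydroxy-4,8-dimethylnon-8-enenitrile | C=C(C)CC[C@@H](O)[C@@](C)(O)CCC#N | intermediate
13 | (4S,5R)-5-[(tert-butyldimethylsilyl)oxy]-4-hydroxy-4,8-dimethylnon-8-enenitrile | C=C(C)CC[C@@H](O[Si](C)(C)C(C)(C)C)[C@@](C)(O)CCC#N | intermediate (not isolated)
14 | (4S,5R)-5-[(tert-butyldimethylsilyl)oxy]-4,8-dimethyl-4-[(trimethylsilyl)oxy]non-8-enenitrile | C=C(C)CC[C@@H](O[Si](C)(C)C(C)(C)C)[C@@](C)(O[Si](C)(C)C)CCC#N | intermediate
15 | (4S,5R)-5-[(tert-butyldimethylsilyl)oxy]-4-methyl-8-oxo-4-[(trimethylsilyl)oxy]nonanenitrile | CC(=O)CC[C@@H](O[Si](C)(C)C(C)(C)C)[C@@](C)(O[Si](C)(C)C)CCC#N | intermediate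
16 | triethyl phosphonoacetate | CCOC(=O)CP(=O)(OCC)OCC | starting material
17 | ethyl (2E,6R,7S)-6-[(tert-butyldimethylsilyl)oxy]-9-cyano-3,7-dimethyl-7-[(trimethylsilyl)oxy]non-2-enoate | CCOC(=O)/C=C(\C)CC[C@@H](O[Si](C)(C)C(C)(C)C)[C@@](C)(O[Si](C)(C)C)CCC#N | intermediate
18 | (4S,5R,8E)-5-[(tert-butyldimethylsilyl)oxy]-10-hydroxy-4,8-dimethyl-4-[(trimethylsilyl)oxy]dec-8-enal | OC/C=C(\C)CC[C@@H](O[Si](C)(C)C(C)(C)C)[C@@](C)(O[Si](C)(C)C)CCC=O | intermediate
19 | (2E,6R,7S)-6-[(tert-butyldimethylsilyl)oxy]-3,7-dimethyl-10-oxo-7-[(trimethylsilyl)oxy]dec-2-en-1-yl acetate | CC(=O)OC/C=C(\C)CC[C@@H](O[Si](C)(C)C(C)(C)C)[C@@](C)(O[Si](C)(C)C)CCC=O | intermediate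
20 | diphenyl phosphite | O=[PH](Oc1ccccc1)Oc1ccccc1 | starting material
21 | allyl bromoacetate (prop-2-en-1-yl 2-bromoacetate) | C=CCOC(=O)CBr | starting material
22 | prop-2-en-1-yl 2-(diphenoxyphosphoryl)acetate | C=CCOC(=O)CP(=O)(Oc1ccccc1)Oc1ccccc1 | intermediate
23 | 5-bromo-2-methylpent-2-ene | CC(C)=CCCBr | starting material
24 | prop-2-en-1-yl 2-(diphenoxyphosphoryl)-6-methylhept-5-enoate (racemic) | C=CCOC(=O)C(CCC=C(C)C)P(=O)(Oc1ccccc1)Oc1ccccc1 | intermediate
25 | prop-2-en-1-yl (2Z,6S,7R,10E)-12-(acetyloxy)-7-[(tert-butyldimethylsilyl)oxy]-6,10-dimethyl-2-(4-methylpent-3-en-1-yl)-6-[(trimethylsilyl)oxy]dodeca-2,10-dienoate | CC(=O)OC/C=C(\C)CC[C@@H](O[Si](C)(C)C(C)(C)C)[C@@](C)(O[Si](C)(C)C)CC/C=C(/CCC=C(C)C)C(=O)OCC=C | intermediate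
26 | (2Z,6S,7R,10E)-12-(acetyloxy)-7-[(tert-butyldimethylsilyl)oxy]-6,10-dimethyl-2-(4-methylpent-3-en-1-yl)-6-[(trimethylsilyl)oxy]dodeca-2,10-dienoic acid | CC(=O)OC/C=C(\C)CC[C@@H](O[Si](C)(C)C(C)(C)C)[C@@](C)(O[Si](C)(C)C)CC/C=C(/CCC=C(C)C)C(=O)O | intermediate (not isolated)
27 | (2Z,6S,7R,10E)-12-(acetyloxy)-7-[(tert-butyldimethylsilyl)oxy]-6-hydroxy-6,10-dimethyl-2-(4-methylpent-3-en-1-yl)dodeca-2,10-dienoic acid | CC(=O)OC/C=C(\C)CC[C@@H](O[Si](C)(C)C(C)(C)C)[C@@](C)(O)CC/C=C(/CCC=C(C)C)C(=O)O | intermediate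
28 | mixed anhydride of acid 27 with 2,4,6-trichlorobenzoic acid | CC(=O)OC/C=C(\C)CC[C@@H](O[Si](C)(C)C(C)(C)C)[C@@](C)(O)CC/C=C(/CCC=C(C)C)C(=O)OC(=O)c1c(Cl)cc(Cl)cc1Cl | intermediate (not isolated)
29 | (2E,6R)-6-[(tert-butyldimethylsilyl)oxy]-3-methyl-6-[(2S)-2-methyl-6-(4-methylpent-3-en-1-yl)-7-oxo-2,3,4,7-tetrahydrooxepin-2-yl]hex-2-en-1-yl acetate | CC(=O)OC/C=C(\C)CC[C@@H](O[Si](C)(C)C(C)(C)C)[C@]1(C)CCC=C(CCC=C(C)C)C(=O)O1 | intermediate
30 | (2E,6R)-6-hydroxy-3-methyl-6-[(2S)-2-methyl-6-(4-methylpent-3-en-1-yl)-7-oxo-2,3,4,7-tetrahydrooxepin-2-yl]hex-2-en-1-yl acetate | CC(=O)OC/C=C(\C)CC[C@@H](O)[C@]1(C)CCC=C(CCC=C(C)C)C(=O)O1 | target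

**Step count**

Total: 18 steps (16 in the main line, 2 for phosphonate 24).
Longest linear sequence: 16 steps from prenol (steps 1–12 and 15–18).

**Steps most likely to fail**

Step 17 (lactonisation). Acyl transfer to the hindered tertiary hydroxyl may be slow, which would give time for oligomerisation and for Z-to-E isomerisation of the activated acid through reversible conjugate addition of DMAP. The fallback closes the ring by olefin metathesis instead of acyl transfer; it sets out from aldehyde 19 and returns at lactone 29. Aldehyde 19 is methylenated by Wittig reaction (Ph3PCH3Br, KN(SiMe3)2, THF, −78 °C) to the terminal alkene F1, and brief treatment with AcOH–H2O–THF removes the trimethylsilyl group to give the tertiary alcohol F2. In parallel, phosphonate 24 is condensed with paraformaldehyde (K2CO3, THF) to the allyl 2-methylidene ester F3, which is deallylated (Pd(PPh3)4, morpholine) to the acrylic acid F4 and converted with oxalyl chloride into the acid chloride F5. Acylation of F2 with F5 (Et3N, DMAP, CH2Cl2, 40 °C) gives the diene ester F6. Ring-closing metathesis with the second-generation Hoveyda–Grubbs catalyst in dilute toluene at 80 °C then joins the monosubstituted alkene and the 1,1-disubstituted acrylate to lactone 29 with loss of ethene. The cis ring alkene is enforced by the ring size, and the trisubstituted alkenes elsewhere are expected to stay out of the reaction.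

Step 7 (key step). Site selectivity between the two oxirane termini may erode, and epoxide migration or salt-induced rearrangement may set in while two organometallic reagents share one flask. The fallback separates the two openings and caps the C6 oxygen between them; it sets out from bis-epoxide 8 and returns at 13, which is then isolated and silylated with TMSOTf to 14. Bis-epoxide 8 is opened with 9 and catalytic CuI alone and quenched, and the epoxy alcohol F7 is isolated. Silylation (TBSOTf, 2,6-lutidine, −78 °C) gives the epoxy silyl ether F8, in which no alkoxide can start a Payne shift. Lithioacetonitrile (THF, −78 °C → rt) then opens the remaining 2,2-disubstituted oxirane at C8 to give 13.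

Step 10 (E-olefination). E selectivity may be incomplete in the olefination of a methyl ketone whose two α-substituents differ little in size, with loss of material on separating the isomers. The fallback fixes the geometry by syn-carbometalation of an alkyne; it sets out from ketone 15 and returns at hydroxy aldehyde 18. Ketone 15 is converted through its kinetic enol phosphate F9 (LiN(iPr)2, ClP(O)(OEt)2, THF, −78 °C) and elimination with further LiN(iPr)2 into the terminal alkyne F10. Zirconium-catalysed carboalumination (Me3Al, Cp2ZrCl2, CH2Cl2) adds methyl and aluminium syn across the triple bond, and trapping of the alkenylalane with paraformaldehyde gives the E allylic alcohol F11 as a single geometric isomer. Reduction of the nitrile with i-Bu2AlH and aqueous work-up then delivers 18.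

**Further compounds**

F1 | step 17 | (2E,6R,7S)-6-[(tert-butyldimethylsilyl)oxy]-3,7-dimethyl-7-[(trimethylsilyl)oxy]undeca-2,10-dien-1-yl acetate | CC(=O)OC/C=C(\C)CC[C@@H](O[Si](C)(C)C(C)(C)C)[C@@](C)(O[Si](C)(C)C)CCC=C
F2 | step 17 | (2E,6R,7S)-6-[(tert-butyldimethylsilyl)oxy]-7-hydroxy-3,7-dimethylundeca-2,10-dien-1-yl acetate | CC(=O)OC/C=C(\C)CC[C@@H](O[Si](C)(C)C(C)(C)C)[C@@](C)(O)CCC=C
F3 | step 17 | prop-2-en-1-yl 6-methyl-2-methylidenehept-5-enoate | C=CCOC(=O)C(=C)CCC=C(C)C
F4 | step 17 | 6-methyl-2-methylidenehept-5-enoic acid | OC(=O)C(=C)CCC=C(C)C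
F5 | step 17 | 6-methyl-2-methylidenehept-5-enoyl chloride | ClC(=O)C(=C)CCC=C(C)C
F6 | step 17 | (5S,6R,9E)-11-(acetyloxy)-6-[(tert-butyldimethylsilyl)oxy]-5,9-dimethylundeca-1,9-dien-5-yl 6-methyl-2-methylidenehept-5-enoate | CC(=O)OC/C=C(\C)CC[C@@H](O[Si](C)(C)C(C)(C)C)[C@@](C)(OC(=O)C(=C)CCC=C(C)C)CCC=C
F7 | step 7 | (1R)-4-methyl-1-[(2S)-2-methyloxiran-2-yl]pent-4-en-1-ol | C=C(C)CC[C@@H](O)[C@]1(C)CO1
F8 | step 7 | tert-butyl(dimethyl){[(1R)-4-methyl-1-[(2S)-2-methyloxiran-2-yl]pent-4-en-1-yl]oxy}silane | C=C(C)CC[C@@H](O[Si](C)(C)C(C)(C)C)[C@]1(C)CO1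
F9 | step 10 | (5R,6S)-5-[(tert-butyldimethylsilyl)oxy]-8-cyano-6-methyl-6-[(trimethylsilyl)oxy]oct-1-en-2-yl diethyl phosphate | C=C(OP(=O)(OCC)OCC)CC[C@@H](O[Si](C)(C)C(C)(C)C)[C@@](C)(O[Si](C)(C)C)CCC#N
F10 | step 10 | (4S,5R)-5-[(tert-butyldimethylsilyl)oxy]-4-methyl-4-[(trimethylsilyl)oxy]non-8-ynenitrile | C#CCC[C@@H](O[Si](C)(C)C(C)(C)C)[C@@](C)(O[Si](C)(C)C)CCC#N
F11 | step 10 | (4S,5R,8E)-5-[(tert-butyldimethylsilyl)oxy]-10-hydroxy-4,8-dimethyl-4-[(trimethylsilyl)oxy]dec-8-enenitrile | OC/C=C(\C)CC[C@@H](O[Si](C)(C)C(C)(C)C)[C@@](C)(O[Si](C)(C)C)CCC#N
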